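The data come from a simulation for an exercise, and the scatter is random.

In a one-step world the excess of right-handed substrate over left-handed substrate would hang on two numbers: a depth x = ln(c charged / c left) of the left-handed substrate, and the selectivity factor s, the ratio of the two substrates' depths:

z = x − x/s, excess = tanh(0.5 z)

common to all: free catalyst 0.5 mol%
- midnight: left-handed substrate 2 mM; right-handed substrate 2 mM; partner 1.2 equiv; impurity 8.2 µM; run made earlier
- spring: left-handed substrate 2 mM; right-handed substrate 2 mM; partner 1.2 equiv; impurity 10 µM; run made earlier
- south-west: left-handed substrate 2.0 mM; right-handed substrate 2.0 mM; partner 1.20 equiv; impurity 6.6 µM; time 5.0 min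
- east: left-handed substrate 2.0 mM; right-handed substrate 2.0 mM; partner 1.20 equiv; impurity 20 µM; time 5.0 min

| run | time / min | right-handed substrate / % | left-handed substrate / % |
|---|---|---|---|
| midnight | 0.667 | 48.4 | 41.4 |
| midnight | 1.33 | 48.8 | 38.8 |
| midnight | 2.00 | 50.1 | 37.0 |
| midnight | 3.00 | 47.9 | 34.3 |
| midnight | 4.00 | 48.2 | 37.8 |
| spring | 0.333 | 49.9 | 49.4 |
| spring | 0.833 | 50.3 | 48.2 |
| spring | 1.50 | 50.0 | 47.5 |
| spring | 2.50 | 50.9 | 48.3 |
| spring | 4.00 | 49.1 | 47.0 |

(scatter of a reading: 1 percentage point)

* which one finishes higher in excess of right-handed substrate over left-handed substrate among what is left of the two ("neither" within 2 percentage points) (south-west / east / neither)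
* excess of right-handed substrate over left-handed substrate among what is left of the two at the end, south-west
* excess of right-handed substrate over left-handed substrate among what is left of the two at the end, east

- free catalyst is single-handed; left-handed substrate and right-handed substrate are mirror images of each other, charged as a racemate, each of them at the stated concentration
- an excess is below zero if the other one leads

Both earlier runs level off, so we average the left-handed readings from 2.00 min on in midnight and from 1.50 min on in spring, which gives depths of 0.318 and 0.0492. The catalyst charge is 10.0 µM; spring's impurity matches it, while midnight leaves a surplus of 1.80 µM. So we take g, the depth gained per µM of catalyst surplus over impurity, 0.150 µM⁻¹, and south-west has a surplus of 3.40 µM.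

Upper bound, partner as in midnight, no right-handed loss: x = 0.558, excess 27.2%

But, taking one partner per left-handed substrate, that depth in south-west asks for 0.855 mM of the 2.40 mM charged, more than the 0.545 mM that midnight's depth asks for. Replacing the partner curve by its mean scales the surplus term by 0.927, and using its end value scales it by 0.833. Midnight's mean right-handed reading gives s, and its lowest gives a low s.

Mean: x = 0.521, s = 11.9, excess 23.4%

Lower bound: x = 0.473, s = 7.42, excess 20.2%

East's impurity exceeds the catalyst, so we place it between zero and the 2.46% that spring's depth gives.

The forecast names south-west, with 30% (25% to 36%) for south-west, above our upper bound, and 0.2% for east, reading that “The impurity therefore seems to titrate the 10 µM catalyst about 1:1 and tightly”.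

The flask gives south-west: 21.0% in south-west and 0.246% in east.

    free catalyst → spent catalyst B (k = 0.0110 s⁻¹)
    partner → decomposed reagent (k = 0.0110 s⁻¹)
    partner + free catalyst + left-handed substrate → free catalyst + left-handed product (k = 1.90 × 10⁶ L² mol⁻² s⁻¹)
    free catalyst + impurity → spent catalyst A (k = 5.40 × 10⁵ L mol⁻¹ s⁻¹)
    partner + free catalyst + right-handed substrate → free catalyst + right-handed product (k = 2.90 × 10⁵ L² mol⁻² s⁻¹)

South-west ends with 0% of its impurity left and spent catalyst A at 66.0% of the catalyst charged, so the part of the catalyst beyond the impurity, the surplus of 3.40 µM, stands at the end as spent catalyst B (32.8%) and free catalyst (1.25%). A neighbour flask, east's recipe with 8.00 µM of impurity, has a surplus of 2.00 µM, for which g gives a depth of 0.348, or 35.3% of the two substrates together as left-handed substrate; that flask ends at 35.7%, with an excess of 14.2%.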